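**Plan**

- Retrosynthesis cuts, in order: the thirteen O-alkyl bonds; the ring C–O–ring D ether (ring C phenoxide plus a ring D aryne); ring D itself (back to a 4-[1-(aryloxy)vinyl]cyclobutenone); then the ring B–O–ring C and ring A–O–ring B ethers (phenol plus bromobenzaldehyde, the formyl group later becoming the next phenol oxygen).
- Enabling feature (rings lettered A to E from the 2,4,6-trihydroxyphenoxy end): ring D is a 1,2,3,5-tetraoxygenated benzene with four unlike oxygens. C1 (O to ring C) is para to C4 (OH), C3 carries OH, C5 carries the ring E oxygen, and C2 and C6 carry H. C1 and C4 can therefore be the two carbonyl carbons of a cyclobutenedione, C3 its alkoxy carbon, C2 its CH, and C5–C6 a 1-(aryloxy)vinyl group that brings ring E in already attached.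
- Forward: rings A, B, C and E are bought as arenes and ring D is the only ring made (semisquarate plus 1-(aryloxy)vinyllithium, then thermal ring expansion to a phenol that is differentiated from its isopropyl and methyl ether neighbours).
- The ring D phenol becomes an ortho-silyl triflate; A, B and C are joined by two etherification/Dakin cycles to a ring C phenol; aryne O-arylation joins the halves; BBr3 frees the thirteen hydroxyls.
- Stereochemistry: the target is achiral; the only stereocentres on the way (the carbinol of the reduced squarate and the quaternary carbon of the cyclobutenone) are racemic and are erased.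

Key step: step 6

Remark: the six numbered starting materials are taken to be catalogue chemicals, and where the ortho-lithiation of step 8 could choose between the two positions next to the carbamate, the isomer expected to dominate is drawn.

**Route**

Step 1
Reactants: 1 diisopropyl squarate
Product: 3 3-isopropoxycyclobut-3-ene-1,2-dione (isopropyl semisquarate), via hydroxycyclobutenone 2 (not isolated)
Conditions: LiAlH(Ot-Bu)3, THF, −78 → 0 °C; aq. NH4Cl; then conc. HCl, CH2Cl2, rt
Reagents that add atoms: water, O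
Why: The bulky hydride should reduce one carbonyl of the squarate (1,2-reduction) to racemic alcohol 2, and acid then ionises the allylic alcohol, water enters at the isopropoxy-stabilised terminus and isopropanol leaves, which is the established reduction–hydrolysis route to semisquarates and removes the stereocentre of 2.

Step 2
Reactants: 4 3,4,5-trimethoxyphenol; 5 trichloroethylene
Product: 6 5-{[(E)-1,2-dichloroethenyl]oxy}-1,2,3-trimethoxybenzene
Conditions: K2CO3, DMF, 70 °C
Reagents that add atoms: none
Why: Base dehydrochlorinates trichloroethylene to dichloroacetylene, to which the phenoxide adds with anti protonation (nucleophilic addition to a haloalkyne), the standard way from phenols to (E)-1,2-dichlorovinyl ethers.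

Step 3
Reactants: 6 5-{[(E)-1,2-dichloroethenyl]oxy}-1,2,3-trimethoxybenzene
Product: 9 5-(ethynyloxy)-1,2,3-trimethoxybenzene, via chloroethynyl ether 7 (not isolated), via lithium acetylide 8 (not isolated)
Conditions: n-BuLi (2.2 equiv), Et2O, −78 → −40 °C; H2O, −78 °C
Reagents that add atoms: none
Why: Vinylic deprotonation and β-elimination of chloride give chloroalkyne 7, chlorine–lithium exchange gives acetylide 8 and protonation gives the aryl ynol ether, the known dichlorovinyl ether to ynol ether elimination sequence.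

Step 4
Reactants: 9 5-(ethynyloxy)-1,2,3-trimethoxybenzene
Product: 10 tributyl[1-(3,4,5-trimethoxyphenoxy)ethenyl]stannane
Conditions: Bu3SnH, Pd(PPh3)4 (2 mol %), THF, 0 °C → rt
Reagents that add atoms: tributyltin hydride, CCCC[SnH](CCCC)CCCC
Why: Hydrostannation catalysed by zerovalent palladium adds syn across the polarised ynol ether with tin at the oxygen-bearing carbon and hydrogen at the terminus, the regiochemistry known for alkoxyalkynes, so the 1-stannylvinyl ether is expected.

Step 5
Reactants: 10 tributyl[1-(3,4,5-trimethoxyphenoxy)ethenyl]stannane; 3 3-isopropoxycyclobut-3-ene-1,2-dione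
Product: 13 rac-3-isopropoxy-4-methoxy-4-[1-(3,4,5-trimethoxyphenoxy)ethenyl]cyclobut-2-en-1-one, via vinyllithium 11 (not isolated), via lithium alkoxide 12 (not isolated)
Conditions: n-BuLi, THF, −78 °C; cannulated into 3, THF, −78 °C; MeOTf, −78 → 0 °C; aq. NaHCO3
Reagents that add atoms: methyl trifluoromethanesulfonate, COS(=O)(=O)C(F)(F)F
Why: Tin–lithium exchange gives the 1-(aryloxy)vinyllithium, which should add 1,2 to the more ketone-like carbonyl of 3 (the one beside the isopropoxy carbon, not the vinylogous ester carbonyl), and the tertiary lithium alkoxide is O-methylated in the same flask by methyl triflate; the quaternary centre forms as a racemate and is erased in step 6.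

Step 6
Reactants: 13 rac-3-isopropoxy-4-methoxy-4-[1-(3,4,5-trimethoxyphenoxy)ethenyl]cyclobut-2-en-1-one
Product: 16 3-isopropoxy-4-methoxy-5-(3,4,5-trimethoxyphenoxy)phenol, via dienylketene 14 (not isolated), via cyclohexadienone 15 (not isolated)
Conditions: toluene (0.01 M, degassed), 110 °C
Reagents that add atoms: none
Why: Heating opens the cyclobutenone by conrotatory 4π electrocyclic cleavage of the C1–C4 bond to dienylketene 14, and a 6π electrocyclisation then bonds the ketene carbon to the CH2 terminus of the aryloxyvinyl group to give cyclohexadienone 15, which enolises to phenol 16. The closest known reaction type is the Moore rearrangement of 4-alkenyl-4-alkoxycyclobutenones to phenols. Ring D is closed by a six-electron disrotatory electrocyclic closure that makes one C–C bond of a six-membered carbocycle, with aromatisation as the driving force. No stereocentre is formed, and the racemic quaternary carbon of 13 is lost in the ring opening. The selectivity needed is torquoselectivity, and the 4-methoxy donor secures it by rotating outward, which turns the vinyl group inward and cis to the ketene. The placement of the four oxygens follows from the connectivity of 13 (carbonyl carbon to C1–OH, isopropoxy carbon to C3, methoxy carbon to C4, aryloxyvinyl carbon to C5), and high dilution limits capture of the ketene by the product phenol.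

Step 7
Reactants: 16 3-isopropoxy-4-methoxy-5-(3,4,5-trimethoxyphenoxy)phenol
Product: 17 3-isopropoxy-4-methoxy-5-(3,4,5-trimethoxyphenoxy)phenyl N-isopropylcarbamate
Conditions: i-PrNCO, Et3N (cat.), CH2Cl2, rt
Reagents that add atoms: isopropyl isocyanate, CC(C)N=C=O
Why: Amine-catalysed addition of the unhindered phenol to the isocyanate (carbamoylation) installs a strong ortho-directing group that can later be removed under mild base.

Step 8
Reactants: 17 3-isopropoxy-4-methoxy-5-(3,4,5-trimethoxyphenoxy)phenyl N-isopropylcarbamate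
Product: 21 5-isopropoxy-4-methoxy-3-(3,4,5-trimethoxyphenoxy)-2-(trimethylsilyl)phenyl N-isopropylcarbamate, via N-silyl carbamate 18 (not isolated), via aryllithium 19 (not isolated), via bis-silyl carbamate 20 (not isolated)
Conditions: TBSOTf, TMEDA, Et2O, 0 °C → rt; n-BuLi, TMEDA, −78 °C; TMSCl, −78 °C → rt; aq. NaHSO4
Reagents that add atoms: chlorotrimethylsilane, C[Si](C)(C)Cl
Why: Directed ortho-metalation of the carbamate, N-silylated in the flask so that it neither eliminates nor rearranges, should lithiate the position flanked by the carbamate and the ring E aryloxy group, and C-silylation there followed by N–Si hydrolysis gives the aryne precursor core; lithiation at the other carbamate-flanked position would lead to an aryne that accepts a nucleophile at the same carbon, so step 15 does not depend on this choice.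

Step 9
Reactants: 21 5-isopropoxy-4-methoxy-3-(3,4,5-trimethoxyphenoxy)-2-(trimethylsilyl)phenyl N-isopropylcarbamate
Product: 23 5-isopropoxy-4-methoxy-3-(3,4,5-trimethoxyphenoxy)-2-(trimethylsilyl)phenyl trifluoromethanesulfonate, via silylphenol 22 (not isolated)
Conditions: DBU, Et2NH, MeCN, 40 °C; then PhNTf2, rt
Reagents that add atoms: N-phenylbis(trifluoromethanesulfonimide), O=S(=O)(N(c1ccccc1)S(=O)(=O)C(F)(F)F)C(F)(F)F
Why: DBU removes the carbamate N–H and expels isopropyl isocyanate (E1cB carbamate cleavage, the isocyanate being trapped by diethylamine), and the 2-silylphenoxide is triflated at once by the mild triflimide before it can protodesilylate, the standard one-flask route to ortho-silylaryl triflates.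

Step 10
Reactants: 24 5-bromo-1,2,3-trimethoxybenzene
Product: 25 6-bromo-2,3,4-trimethoxybenzaldehyde
Conditions: Cl2CHOMe, TiCl4, CH2Cl2, 0 °C → rt; ice/aq. HCl
Reagents that add atoms: dichloromethyl methyl ether, COC(Cl)Cl; water, O
Why: Rieche formylation attacks the only kind of free ring position, which is para to one methoxy group and ortho to another, and hydrolysis on work-up gives the aldehyde ortho to bromine.

Step 11
Reactants: 26 2,4,6-trimethoxyphenol; 27 4-bromo-2,6-dimethoxybenzaldehyde
Product: 28 2,6-dimethoxy-4-(2,4,6-trimethoxyphenoxy)benzaldehyde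
Conditions: CuI (10 mol %), picolinic acid (20 mol %), K3PO4, DMSO, 90 °C, Ar
Reagents that add atoms: none
Why: Ullmann-type diaryl ether synthesis with the CuI–picolinic acid catalyst, which accepts 2,6-disubstituted phenols, is favoured here because the aryl bromide is unhindered and activated by its para-formyl group.

Step 12
Reactants: 28 2,6-dimethoxy-4-(2,4,6-trimethoxyphenoxy)benzaldehyde
Product: 30 2,6-dimethoxy-4-(2,4,6-trimethoxyphenoxy)phenol, via aryl formate 29 (not isolated)
Conditions: mCPBA (1.2 equiv), NaHCO3, CH2Cl2, 0 °C → rt; Na2S2O3; then K2CO3, MeOH, rt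
Reagents that add atoms: 3-chloroperoxybenzoic acid, OOC(=O)c1cccc(Cl)c1
Why: Baeyer–Villiger (Dakin-type) oxidation of the aldehyde proceeds by migration of the electron-rich aryl group with its two ortho-methoxy donors to give formate 29, and methanolysis releases the phenol that carries the future ring B–ring C oxygen.

Step 13
Reactants: 30 2,6-dimethoxy-4-(2,4,6-trimethoxyphenoxy)phenol; 25 6-bromo-2,3,4-trimethoxybenzaldehyde
Product: 31 6-[2,6-dimethoxy-4-(2,4,6-trimethoxyphenoxy)phenoxy]-2,3,4-trimethoxybenzaldehyde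
Conditions: CuI (20 mol %), picolinic acid (40 mol %), K3PO4, DMSO, 100 °C, Ar
Reagents that add atoms: none
Why: A second Ullmann-type etherification should succeed because an ortho-formyl group accelerates copper insertion into the C–Br bond and the picolinic acid system tolerates the 2,6-dimethoxyphenoxide.

Step 14
Reactants: 31 6-[2,6-dimethoxy-4-(2,4,6-trimethoxyphenoxy)phenoxy]-2,3,4-trimethoxybenzaldehyde
Product: 33 6-[2,6-dimethoxy-4-(2,4,6-trimethoxyphenoxy)phenoxy]-2,3,4-trimethoxyphenol, via aryl formate 32 (not isolated)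
Conditions: mCPBA (1.2 equiv), NaHCO3, CH2Cl2, 0 °C → rt; Na2S2O3; then K2CO3, MeOH, rt
Reagents that add atoms: 3-chloroperoxybenzoic acid, OOC(=O)c1cccc(Cl)c1
Why: The same Baeyer–Villiger (Dakin-type) oxidation turns the formyl carbon into the ring C hydroxyl that sits between the ring B ether and a methoxy group, which is the oxygen destined for ring D.

Step 15
Reactants: 33 6-[2,6-dimethoxy-4-(2,4,6-trimethoxyphenoxy)phenoxy]-2,3,4-trimethoxyphenol; 23 5-isopropoxy-4-methoxy-3-(3,4,5-trimethoxyphenoxy)-2-(trimethylsilyl)phenyl trifluoromethanesulfonate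
Product: 35 2-{4-[2-(3-isopropoxy-4-methoxy-5-(3,4,5-trimethoxyphenoxy)phenoxy)-3,4,5-trimethoxyphenoxy]-3,5-dimethoxyphenoxy}-1,3,5-trimethoxybenzene, via aryne 34 (not isolated)
Conditions: CsF (3 equiv), MeCN, rt → 40 °C; 23 (1.5 equiv)
Reagents that add atoms: none
Why: Fluoride-induced 1,2-elimination of the ortho-silylaryl triflate gives 3-aryloxyaryne 34, and the caesium phenoxide of 33 should add at the aryne carbon remote from the flanking aryloxy group (the former triflate carbon, as for 3-alkoxyarynes) before the aryl anion takes the phenol proton; this aryne O-arylation tolerates a di-ortho-substituted phenoxide.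

Step 16
Reactants: 35 2-{4-[2-(3-isopropoxy-4-methoxy-5-(3,4,5-trimethoxyphenoxy)phenoxy)-3,4,5-trimethoxyphenoxy]-3,5-dimethoxyphenoxy}-1,3,5-trimethoxybenzene
Product: 36 CNP0154768.0, 2-{4-[2-(3,4-dihydroxy-5-(3,4,5-trihydroxyphenoxy)phenoxy)-3,4,5-trihydroxyphenoxy]-3,5-dihydroxyphenoxy}benzene-1,3,5-triol
Conditions: BBr3 (40 equiv), CH2Cl2, −78 °C → rt; MeOH, then H2O; Ar; Sephadex LH-20
Reagents that add atoms: none
Why: Lewis-acid ether cleavage by BBr3 removes the twelve methyl groups and the isopropyl group by bromide attack at sp3 carbon, while the four diaryl ether bonds offer no such carbon and should survive, and hydrolysis of the borates frees the thirteen phenols.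

**Compound list**

1 | diisopropyl squarate (3,4-diisopropoxycyclobut-3-ene-1,2-dione) | CC(C)OC1=C(OC(C)C)C(=O)C1=O | starting material
2 | rac-4-hydroxy-2,3-diisopropoxycyclobut-2-en-1-one | CC(C)OC1=C(OC(C)C)C(=O)C1O | intermediate
3 | 3-isopropoxycyclobut-3-ene-1,2-dione (isopropyl semisquarate) | CC(C)OC1=CC(=O)C1=O | intermediate
4 | 3,4,5-trimethoxyphenol | COc1cc(O)cc(OC)c1OC | starting material
5 | trichloroethylene | ClC=C(Cl)Cl | starting material
6 | 5-{[(E)-1,2-dichloroethenyl]oxy}-1,2,3-trimethoxybenzene | COc1cc(O/C(Cl)=C\Cl)cc(OC)c1OC | intermediate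
7 | 5-[(chloroethynyl)oxy]-1,2,3-trimethoxybenzene | ClC#COc1cc(OC)c(OC)c(OC)c1 | intermediate
8 | lithium 2-(3,4,5-trimethoxyphenoxy)ethynide | [Li]C#COc1cc(OC)c(OC)c(OC)c1 | intermediate
9 | 5-(ethynyloxy)-1,2,3-trimethoxybenzene | C#COc1cc(OC)c(OC)c(OC)c1 | intermediate
10 | tributyl[1-(3,4,5-trimethoxyphenoxy)ethenyl]stannane | CCCC[Sn](CCCC)(CCCC)C(=C)Oc1cc(OC)c(OC)c(OC)c1 | intermediate
11 | 1-(3,4,5-trimethoxyphenoxy)ethenyllithium | [Li]C(=C)Oc1cc(OC)c(OC)c(OC)c1 | intermediate
12 | lithium alkoxide of rac-4-hydroxy-3-isopropoxy-4-[1-(3,4,5-trimethoxyphenoxy)ethenyl]cyclobut-2-en-1-one | [Li]OC1(C(=C)Oc2cc(OC)c(OC)c(OC)c2)C(OC(C)C)=CC1=O | intermediate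
13 | rac-3-isopropoxy-4-methoxy-4-[1-(3,4,5-trimethoxyphenoxy)ethenyl]cyclobut-2-en-1-one | CC(C)OC1=CC(=O)C1(OC)C(=C)Oc1cc(OC)c(OC)c(OC)c1 | intermediate
14 | (3Z)-3-isopropoxy-4-methoxy-5-(3,4,5-trimethoxyphenoxy)hexa-1,3,5-trien-1-one (dienylketene) | CC(C)O/C(C=C=O)=C(OC)/C(=C)Oc1cc(OC)c(OC)c(OC)c1 | intermediate
15 | 3-isopropoxy-4-methoxy-5-(3,4,5-trimethoxyphenoxy)cyclohexa-2,4-dien-1-one | CC(C)OC1=CC(=O)CC(Oc2cc(OC)c(OC)c(OC)c2)=C1OC | intermediate
16 | 3-isopropoxy-4-methoxy-5-(3,4,5-trimethoxyphenoxy)phenol | CC(C)Oc1cc(O)cc(Oc2cc(OC)c(OC)c(OC)c2)c1OC | intermediate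
17 | 3-isopropoxy-4-methoxy-5-(3,4,5-trimethoxyphenoxy)phenyl N-isopropylcarbamate | CC(C)NC(=O)Oc1cc(OC(C)C)c(OC)c(Oc2cc(OC)c(OC)c(OC)c2)c1 | intermediate
18 | 3-isopropoxy-4-methoxy-5-(3,4,5-trimethoxyphenoxy)phenyl N-(tert-butyldimethylsilyl)-N-isopropylcarbamate | CC(C)N(C(=O)Oc1cc(OC(C)C)c(OC)c(Oc2cc(OC)c(OC)c(OC)c2)c1)[Si](C)(C)C(C)(C)C | intermediate
19 | 2-lithio derivative of 18 (lithium between the carbamate and the ring E aryloxy group) | [Li]c1c(OC(=O)N(C(C)C)[Si](C)(C)C(C)(C)C)cc(OC(C)C)c(OC)c1Oc1cc(OC)c(OC)c(OC)c1 | intermediate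
20 | 5-isopropoxy-4-methoxy-3-(3,4,5-trimethoxyphenoxy)-2-(trimethylsilyl)phenyl N-(tert-butyldimethylsilyl)-N-isopropylcarbamate | CC(C)N(C(=O)Oc1cc(OC(C)C)c(OC)c(Oc2cc(OC)c(OC)c(OC)c2)c1[Si](C)(C)C)[Si](C)(C)C(C)(C)C | intermediate
21 | 5-isopropoxy-4-methoxy-3-(3,4,5-trimethoxyphenoxy)-2-(trimethylsilyl)phenyl N-isopropylcarbamate | CC(C)NC(=O)Oc1cc(OC(C)C)c(OC)c(Oc2cc(OC)c(OC)c(OC)c2)c1[Si](C)(C)C | intermediate
22 | 5-isopropoxy-4-methoxy-3-(3,4,5-trimethoxyphenoxy)-2-(trimethylsilyl)phenol | CC(C)Oc1cc(O)c([Si](C)(C)C)c(Oc2cc(OC)c(OC)c(OC)c2)c1OC | intermediate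
23 | 5-isopropoxy-4-methoxy-3-(3,4,5-trimethoxyphenoxy)-2-(trimethylsilyl)phenyl trifluoromethanesulfonate | CC(C)Oc1cc(OS(=O)(=O)C(F)(F)F)c([Si](C)(C)C)c(Oc2cc(OC)c(OC)c(OC)c2)c1OC | intermediate
24 | 5-bromo-1,2,3-trimethoxybenzene | COc1cc(Br)cc(OC)c1OC | starting material
25 | 6-bromo-2,3,4-trimethoxybenzaldehyde | COc1cc(Br)c(C=O)c(OC)c1OC | intermediate
26 | 2,4,6-trimethoxyphenol | COc1cc(OC)c(O)c(OC)c1 | starting material
27 | 4-bromo-2,6-dimethoxybenzaldehyde | COc1cc(Br)cc(OC)c1C=O | starting material
28 | 2,6-dimethoxy-4-(2,4,6-trimethoxyphenoxy)benzaldehyde | COc1cc(OC)c(Oc2cc(OC)c(C=O)c(OC)c2)c(OC)c1 | intermediate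
29 | 2,6-dimethoxy-4-(2,4,6-trimethoxyphenoxy)phenyl formate | COc1cc(OC)c(Oc2cc(OC)c(OC=O)c(OC)c2)c(OC)c1 | intermediate
30 | 2,6-dimethoxy-4-(2,4,6-trimethoxyphenoxy)phenol | COc1cc(OC)c(Oc2cc(OC)c(O)c(OC)c2)c(OC)c1 | intermediate
31 | 6-[2,6-dimethoxy-4-(2,4,6-trimethoxyphenoxy)phenoxy]-2,3,4-trimethoxybenzaldehyde | COc1cc(OC)c(Oc2cc(OC)c(Oc3cc(OC)c(OC)c(OC)c3C=O)c(OC)c2)c(OC)c1 | intermediate
32 | 6-[2,6-dimethoxy-4-(2,4,6-trimethoxyphenoxy)phenoxy]-2,3,4-trimethoxyphenyl formate | COc1cc(OC)c(Oc2cc(OC)c(Oc3cc(OC)c(OC)c(OC)c3OC=O)c(OC)c2)c(OC)c1 | intermediate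
33 | 6-[2,6-dimethoxy-4-(2,4,6-trimethoxyphenoxy)phenoxy]-2,3,4-trimethoxyphenol | COc1cc(OC)c(Oc2cc(OC)c(Oc3cc(OC)c(OC)c(OC)c3O)c(OC)c2)c(OC)c1 | intermediate
34 | 5-isopropoxy-4-methoxy-3-(3,4,5-trimethoxyphenoxy)benzyne | CC(C)OC1=CC#CC(Oc2cc(OC)c(OC)c(OC)c2)=C1OC | intermediate
35 | 2-{4-[2-(3-isopropoxy-4-methoxy-5-(3,4,5-trimethoxyphenoxy)phenoxy)-3,4,5-trimethoxyphenoxy]-3,5-dimethoxyphenoxy}-1,3,5-trimethoxybenzene (dodecamethyl isopropyl ether of the target) | COc1cc(OC)c(Oc2cc(OC)c(Oc3cc(OC)c(OC)c(OC)c3Oc3cc(OC(C)C)c(OC)c(Oc4cc(OC)c(OC)c(OC)c4)c3)c(OC)c2)c(OC)c1 | intermediate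
36 | CNP0154768.0, 2-{4-[2-(3,4-dihydroxy-5-(3,4,5-trihydroxyphenoxy)phenoxy)-3,4,5-trihydroxyphenoxy]-3,5-dihydroxyphenoxy}benzene-1,3,5-triol | Oc1cc(O)c(Oc2cc(O)c(Oc3cc(O)c(O)c(O)c3Oc3cc(O)c(O)c(Oc4cc(O)c(O)c(O)c4)c3)c(O)c2)c(O)c1 | target

**Count and risks**

Total step count: 16. Longest linear sequence: 10 steps (from 4 through steps 2, 3, 4, 5, 6, 7, 8, 9, 15 and 16).

Steps most likely to fail:

Step 5. The α-oxygenated vinyllithium may be lost by α-elimination of aryloxide while the tin–lithium exchange is still running, the crowded tertiary alkoxide may be only partly captured by methyl triflate, and the enol ether may hydrolyse on work-up. The fallback sets out from ethynyl ether 9 and returns at 13. Markovnikov addition of HBr (bromotrimethylsilane and methanol in CH2Cl2 at −40 °C) would give 5-[(1-bromoethenyl)oxy]-1,2,3-trimethoxybenzene F1. Bromine–lithium exchange with t-BuLi (2 equiv) in THF/Et2O/pentane at −100 °C would give vinyllithium 11 faster and colder than the tin route. Addition to 3 (through alkoxide 12) and an NH4Cl quench would give the isolable tertiary alcohol rac-4-hydroxy-3-isopropoxy-4-[1-(3,4,5-trimethoxyphenoxy)ethenyl]cyclobut-2-en-1-one F2. Methylation of the neutral alcohol with MeI and Ag2O in MeCN would then give 13.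

Step 13. Coupling of a di-ortho-substituted, easily oxidised phenoxide with an ortho-substituted aryl bromide may stall, so that oxidation of the hydroquinone-type phenol or reduction of the bromide takes over. The fallback sets out from phenol 30 and returns at aldehyde 31. 6-Fluoro-2,3,4-trimethoxybenzaldehyde F3 would be made from 5-fluoro-1,2,3-trimethoxybenzene by lithiation between fluorine and methoxy (n-BuLi, THF, −78 °C) and a DMF quench, and would replace bromide 25. The ether would then be formed without copper by nucleophilic aromatic substitution (Cs2CO3, DMSO, 120 °C), the ortho-formyl group stabilising the anionic adduct.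

Step 16. Cleavage of thirteen ethers may stop at partly alkylated mixtures, the isopropyl cation may alkylate the electron-rich rings, and the free polyphenol may oxidise during isolation. The fallback sets out from 35 and returns at 36. The crude product of the BBr3 cleavage would be peracetylated without isolation (Ac2O, pyridine, DMAP) to the tridecaacetate of 36 F4, which is stable to air and silica and can be separated from incompletely cleaved material. Acid methanolysis (AcCl in degassed MeOH, rt) would then release 36.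

**Further compounds**

F1 | step 5 | 5-[(1-bromoethenyl)oxy]-1,2,3-trimethoxybenzene | BrC(=C)Oc1cc(OC)c(OC)c(OC)c1
F2 | step 5 | rac-4-hydroxy-3-isopropoxy-4-[1-(3,4,5-trimethoxyphenoxy)ethenyl]cyclobut-2-en-1-one | CC(C)OC1=CC(=O)C1(O)C(=C)Oc1cc(OC)c(OC)c(OC)c1
F3 | step 13 | 6-fluoro-2,3,4-trimethoxybenzaldehyde | COc1cc(F)c(C=O)c(OC)c1OC
F4 | step 16 | tridecaacetate of 36 | CC(=O)Oc1cc(OC(C)=O)c(Oc2cc(OC(C)=O)c(Oc3cc(OC(C)=O)c(OC(C)=O)c(OC(C)=O)c3Oc3cc(OC(C)=O)c(OC(C)=O)c(Oc4cc(OC(C)=O)c(OC(C)=O)c(OC(C)=O)c4)c3)c(OC(C)=O)c2)c(OC(C)=O)c1
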